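## Retrosynthetic overview

1. Rings: A is the methyl ester end, B the middle, C the free resorcinol end. The plan rests on ring A, the only ring with two unlike oxygens: a methyl ether on C2 and the depside oxygen on C4, set around the C1 ester and the C6 methyl. Direct alkylation of an orsellinate gives this pattern the wrong way round.
2. Cutting the O4(A)–carbonyl(B) ester bond gives the ring A phenol and a tribenzylated B–C acid. Cutting the O4(B)–carbonyl(C) ester bond traces both acyl units to orsellinic acid, so rings B and C are bought.
3. Ring A is the only ring built. C1–C2, C3–C4 and C4–C5 come from an ester-bearing vinylketene and methoxyacetylene. The ketene arises by Wolff shift from methyl 2-diazo-4-methyl-3-oxopent-4-enoate, itself made from methyl acetate and methacrolein.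
4. Order: ring A (steps 1–5), B–C acid in parallel (steps 6–11), union and global hydrogenolysis (steps 12–13).

Key step: step 5

Remark on the chemistry: the target has no stereocentre. Compounds 5 and 12 are racemic and lose their centres in the next transformation. Compounds 7 and 10 are handled cold, in solution and behind a shield.

## Route

Step 1
Reactants: 1 methyl acetate; 2 methacrolein
Product: 5 methyl 3-hydroxy-4-methylpent-4-enoate (racemic), via lithium enolate of methyl acetate 3 (not isolated), via lithium aldolate 4 (not isolated)
Conditions: LiN(iPr)2, THF, -78 °C, 1; then 2, -78 °C; then 1 M HCl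
Reagents that add atoms: none
Why: In this directed aldol addition a preformed lithium ester enolate attacks the enal at the carbonyl carbon under kinetic control at low temperature; the carbinol centre forms racemic and is erased in step 2.

Step 2
Reactants: 5 methyl 3-hydroxy-4-methylpent-4-enoate
Product: 6 methyl 4-methyl-3-oxopent-4-enoate
Conditions: Dess-Martin periodinane, CH2Cl2, 0 °C to rt
Reagents that add atoms: none
Why: Dess-Martin oxidation takes the secondary allylic alcohol to the enone under mild, non-aqueous conditions without heating, which spares the polymerisable Nazarov-type keto ester.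

Step 3
Reactants: 6 methyl 4-methyl-3-oxopent-4-enoate
Product: 7 methyl 2-diazo-4-methyl-3-oxopent-4-enoate
Conditions: 4-acetamidobenzenesulfonyl azide (p-ABSA), Et3N, MeCN, 0 °C
Reagents that add atoms: 4-acetamidobenzenesulfonyl azide, CC(=O)Nc1ccc(cc1)S(=O)(=O)N=[N+]=[N-]
Why: In this Regitz diazo transfer the enolate of the 1,3-dicarbonyl attacks the terminal azide nitrogen and the adduct fragments to the diazo compound and the sulfonamide, while the methyl group on the enone slows conjugate self-addition.

Step 4
Reactants: 8 chloroacetaldehyde dimethyl acetal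
Product: 10 methoxyacetylene, via sodium methoxyacetylide 9 (not isolated)
Conditions: NaNH2 (3 equiv), liq. NH3, -33 °C; NH3 evaporated; cold satd aq NaCl, -70 °C to rt; distilled into a -78 °C receiver and kept as a cold CH2Cl2 solution
Reagents that add atoms: none
Why: This double base-induced 1,2-elimination (methanol, then HCl) is the established route from chloroacetals to alkoxyacetylenes, and the third equivalent of amide holds the product as its acetylide until hydrolysis.

Step 5
Reactants: 7 methyl 2-diazo-4-methyl-3-oxopent-4-enoate; 10 methoxyacetylene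
Product: 15 methyl 4-hydroxy-2-methoxy-6-methylbenzoate, via vinylketene 11 (not isolated), via vinylcyclobutenone 12 (not isolated), via dienylketene 13 (not isolated), via cyclohexadienone 14 (not isolated)
Conditions: 7 + 10 (excess), degassed CH2Cl2, hν 254 nm (low-pressure Hg lamps, quartz), 0 °C, dry-ice condenser with gas outlet; then concentrate, toluene, 80-110 °C
Reagents that add atoms: none
Why: Proposed new method: irradiation expels N2 from 7 and the isopropenyl group, a far better migrating group than the ester methoxy, shifts from the ketone carbon to the carbene carbon (photochemical Wolff rearrangement, which also makes C1-C6) to give the ester-bearing vinylketene 11; the closest known reaction type is the Danheiser benzannulation of unsaturated diazo ketones with alkoxyacetylenes, which has not been shown for a 2-diazo-3-oxo-4-enoate. The unsubstituted, nucleophilic carbon of 10 attacks the ketene carbonyl carbon (C3-C4) and the oxygen-stabilised cationic carbon is then captured by the ketene alpha carbon (C1-C2), a polar stepwise (2+2) cycloaddition giving 12. Warming opens 12 by conrotatory four-electron cleavage of the bond between the quaternary carbon and the carbonyl carbon, and the (Z)-dienylketene 13 closes ring A by a disrotatory six-electron electrocyclisation of the ketene carbon onto the CH2 terminus (C4-C5, six-membered, all-carbon), after which 14 enolises irreversibly to the phenol. No stereocentre is carried forward, since the quaternary centre of 12 forms racemic and becomes the planar C1. Three selectivities are needed: orientation, fixed by the polarisation of the ynol ether so that its oxygen-bearing carbon becomes C2; (2+2) over hetero-(4+2) addition across the ester carbonyl, favoured because an ester oxygen is a weak terminus and vinylketenes react through the ketene C=C bond and not as dienes; and inward rotation of the isopropenyl group, which need not be kinetic because the ring opening is reversible and only 13 is drained by aromatisation. The ketene carbonyl thus emerges as the only free hydroxyl (C4) while C2 already carries its methyl ether.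

Step 6
Reactants: 16 orsellinic acid
Product: 17 benzyl 2,4-bis(benzyloxy)-6-methylbenzoate
Conditions: BnBr (3.5 equiv), K2CO3, DMF, rt to 50 °C
Reagents that add atoms: benzyl bromide, BrCc1ccccc1
Why: Carboxylate alkylation and Williamson etherification with excess halide should cap all three acidic sites, and early ester formation removes the tendency of the free acid to decarboxylate.

Step 7
Reactants: 17 benzyl 2,4-bis(benzyloxy)-6-methylbenzoate
Product: 19 2,4-bis(benzyloxy)-6-methylbenzoic acid, via potassium carboxylate 18 (not isolated)
Conditions: KOH, DMSO/H2O, 90 °C; then cold dilute HCl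
Reagents that add atoms: potassium hydroxide, [K+].[OH-]
Why: Saponification of the doubly ortho-substituted ester needs poorly solvated hydroxide in hot aqueous DMSO, conditions to which benzyl aryl ethers are inert.

Step 8
Reactants: 16 orsellinic acid
Product: 20 allyl 2,4-dihydroxy-6-methylbenzoate (allyl orsellinate)
Conditions: allyl bromide (1 equiv), KHCO3, DMF, rt
Reagents that add atoms: allyl bromide, C=CCBr
Why: This is a chemoselective SN2 carboxylate alkylation, because hydrogen carbonate deprotonates only the carboxylic acid and both phenols stay free.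

Step 9
Reactants: 19 2,4-bis(benzyloxy)-6-methylbenzoic acid; 20 allyl 2,4-dihydroxy-6-methylbenzoate
Product: 22 allyl 4-{[2,4-bis(benzyloxy)-6-methylbenzoyl]oxy}-2-hydroxy-6-methylbenzoate, via mixed trifluoroacetic anhydride 21 (not isolated)
Conditions: (CF3CO)2O, toluene, 0 °C to rt
Reagents that add atoms: none
Why: In this mixed-anhydride esterification, the classical depside coupling, the activated electron-rich aroyl unit acylates the unhindered 4-OH of 20, while the 2-OH is hydrogen-bonded to the neighbouring ester and crowded and should stay free.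

Step 10
Reactants: 22 allyl 4-{[2,4-bis(benzyloxy)-6-methylbenzoyl]oxy}-2-hydroxy-6-methylbenzoate
Product: 23 allyl 2-(benzyloxy)-4-{[2,4-bis(benzyloxy)-6-methylbenzoyl]oxy}-6-methylbenzoate
Conditions: BnBr, K2CO3, dry DMF, rt
Reagents that add atoms: benzyl bromide, BrCc1ccccc1
Why: Williamson etherification caps the one remaining phenol under anhydrous carbonate conditions, which the hindered aryl ester link and the allyl ester tolerate.

Step 11
Reactants: 23 allyl 2-(benzyloxy)-4-{[2,4-bis(benzyloxy)-6-methylbenzoyl]oxy}-6-methylbenzoate
Product: 24 2-(benzyloxy)-4-{[2,4-bis(benzyloxy)-6-methylbenzoyl]oxy}-6-methylbenzoic acid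
Conditions: Pd(PPh3)4 (cat.), N-methylaniline, THF, rt
Reagents that add atoms: none
Why: In this Tsuji-Trost deallylation zerovalent palladium ionises only the allyl ester, and the weakly basic aniline traps the allyl fragment without aminolysis of the depside link or loss of benzyl ethers.

Step 12
Reactants: 24 2-(benzyloxy)-4-{[2,4-bis(benzyloxy)-6-methylbenzoyl]oxy}-6-methylbenzoic acid; 15 methyl 4-hydroxy-2-methoxy-6-methylbenzoate
Product: 26 methyl 4-{[2-(benzyloxy)-4-{[2,4-bis(benzyloxy)-6-methylbenzoyl]oxy}-6-methylbenzoyl]oxy}-2-methoxy-6-methylbenzoate, via mixed trifluoroacetic anhydride 25 (not isolated)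
Conditions: (CF3CO)2O, toluene, 0 °C to rt
Reagents that add atoms: none
Why: The same mixed-anhydride depside esterification applies, and since 15 offers a single hydroxyl (O-4) and 24 has no free phenol, no site selectivity is required.

Step 13
Reactants: 26 protected tridepside
Product: 27 methyl 4-{[4-{[2,4-dihydroxy-6-methylbenzoyl]oxy}-2-hydroxy-6-methylbenzoyl]oxy}-2-methoxy-6-methylbenzoate (target)
Conditions: H2 (1 atm), 10% Pd/C, EtOAc, rt
Reagents that add atoms: none
Why: Catalytic hydrogenolysis cleaves the three benzyl aryl ethers under neutral conditions in a non-nucleophilic solvent, leaving both depside links, the methyl ester and the methyl ether intact.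

## Compound list

1 | methyl acetate | COC(C)=O | starting material
2 | methacrolein | CC(=C)C=O | starting material
3 | lithium enolate of methyl acetate | [Li+].[O-]C(=C)OC | intermediate
4 | lithium aldolate of 5 (racemic) | [Li+].[O-]C(CC(=O)OC)C(C)=C | intermediate
5 | methyl 3-hydroxy-4-methylpent-4-enoate (racemic) | COC(=O)CC(O)C(C)=C | intermediate
6 | methyl 4-methyl-3-oxopent-4-enoate | COC(=O)CC(=O)C(C)=C | intermediate
7 | methyl 2-diazo-4-methyl-3-oxopent-4-enoate | COC(=O)C(=[N+]=[N-])C(=O)C(C)=C | intermediate
8 | chloroacetaldehyde dimethyl acetal | COC(CCl)OC | starting material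
9 | sodium methoxyacetylide | [Na+].[C-]#COC | intermediate
10 | methoxyacetylene | COC#C | intermediate
11 | methyl 3-methyl-2-(oxomethylidene)but-3-enoate (vinylketene) | COC(=O)C(=C=O)C(C)=C | intermediate
12 | methyl 2-methoxy-4-oxo-1-(prop-1-en-2-yl)cyclobut-2-ene-1-carboxylate (racemic) | COC(=O)C1(C(C)=C)C(OC)=CC1=O | intermediate
13 | methyl (2Z)-3-methoxy-5-oxo-2-(prop-1-en-2-yl)penta-2,4-dienoate (dienylketene) | C=C(C)/C(C(=O)OC)=C(OC)\C=C=O | intermediate
14 | methyl 6-methoxy-2-methyl-4-oxocyclohexa-1,5-diene-1-carboxylate | COC(=O)C1=C(C)CC(=O)C=C1OC | intermediate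
15 | methyl 4-hydroxy-2-methoxy-6-methylbenzoate | COC(=O)c1c(C)cc(O)cc1OC | intermediate
16 | orsellinic acid (2,4-dihydroxy-6-methylbenzoic acid) | Cc1cc(O)cc(O)c1C(=O)O | starting material
17 | benzyl 2,4-bis(benzyloxy)-6-methylbenzoate | Cc1cc(OCc2ccccc2)cc(OCc2ccccc2)c1C(=O)OCc1ccccc1 | intermediate
18 | potassium 2,4-bis(benzyloxy)-6-methylbenzoate | Cc1cc(OCc2ccccc2)cc(OCc2ccccc2)c1C(=O)[O-].[K+] | intermediate
19 | 2,4-bis(benzyloxy)-6-methylbenzoic acid | Cc1cc(OCc2ccccc2)cc(OCc2ccccc2)c1C(=O)O | intermediate
20 | allyl 2,4-dihydroxy-6-methylbenzoate | C=CCOC(=O)c1c(C)cc(O)cc1O | intermediate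
21 | 2,4-bis(benzyloxy)-6-methylbenzoic trifluoroacetic anhydride | Cc1cc(OCc2ccccc2)cc(OCc2ccccc2)c1C(=O)OC(=O)C(F)(F)F | intermediate
22 | allyl 4-{[2,4-bis(benzyloxy)-6-methylbenzoyl]oxy}-2-hydroxy-6-methylbenzoate | C=CCOC(=O)c1c(C)cc(OC(=O)c2c(C)cc(OCc3ccccc3)cc2OCc2ccccc2)cc1O | intermediate
23 | allyl 2-(benzyloxy)-4-{[2,4-bis(benzyloxy)-6-methylbenzoyl]oxy}-6-methylbenzoate | C=CCOC(=O)c1c(C)cc(OC(=O)c2c(C)cc(OCc3ccccc3)cc2OCc2ccccc2)cc1OCc1ccccc1 | intermediate
24 | 2-(benzyloxy)-4-{[2,4-bis(benzyloxy)-6-methylbenzoyl]oxy}-6-methylbenzoic acid | OC(=O)c1c(C)cc(OC(=O)c2c(C)cc(OCc3ccccc3)cc2OCc2ccccc2)cc1OCc1ccccc1 | intermediate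
25 | 2-(benzyloxy)-4-{[2,4-bis(benzyloxy)-6-methylbenzoyl]oxy}-6-methylbenzoic trifluoroacetic anhydride | FC(F)(F)C(=O)OC(=O)c1c(C)cc(OC(=O)c2c(C)cc(OCc3ccccc3)cc2OCc2ccccc2)cc1OCc1ccccc1 | intermediate
26 | methyl 4-{[2-(benzyloxy)-4-{[2,4-bis(benzyloxy)-6-methylbenzoyl]oxy}-6-methylbenzoyl]oxy}-2-methoxy-6-methylbenzoate | COC(=O)c1c(C)cc(OC(=O)c2c(C)cc(OC(=O)c3c(C)cc(OCc4ccccc4)cc3OCc3ccccc3)cc2OCc2ccccc2)cc1OC | intermediate
27 | methyl 4-{[4-{[2,4-dihydroxy-6-methylbenzoyl]oxy}-2-hydroxy-6-methylbenzoyl]oxy}-2-methoxy-6-methylbenzoate (CNP0503951.0) | COC(=O)c1c(C)cc(OC(=O)c2c(C)cc(OC(=O)c3c(C)cc(O)cc3O)cc2O)cc1OC | target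

## Counts and risks

Total step count: 13.
Longest linear sequence: 7 steps from orsellinic acid (steps 6, 7, 9, 10, 11, 12, 13). The ring A branch runs 6 steps (1, 2, 3, 5, 12, 13).

**1. Step 5 (new method).**
- The ketene may be captured across its ester carbonyl in the hetero-(4+2) mode.
- The carbene may be intercepted by the ynol ether before the vinyl shift.
- The ring opening may turn the ester inward, so that closure goes through the ester oxygen and not the CH2 terminus.
- The volatile alkyne may be lost with the nitrogen stream.
- The phenol formed may be acylated by remaining ketene or degraded by further irradiation.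

Fallback with known chemistry, setting out from 16 and returning at 15. The carboxyl group is alkylated with MeI and KHCO3 in DMF to give methyl orsellinate F1. The unchelated O-4 is benzylated with one equivalent of BnBr and K2CO3 in acetone to give methyl 4-(benzyloxy)-2-hydroxy-6-methylbenzoate F2. The chelated O-2 is then methylated with MeI and K2CO3 in DMF to give methyl 4-(benzyloxy)-2-methoxy-6-methylbenzoate F3. Hydrogenolysis (H2, Pd/C, EtOAc) frees O-4 and gives 15.

**2. Step 3.** The amine base may trigger conjugate self-addition and polymerisation of the enone keto ester faster than diazo transfer, and the same decay may already start while 6 is stored.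

Fallback that installs the diazo group before the ketone exists, setting out from 2 and returning at 7. Methyl diazoacetate F4 is made from glycine methyl ester hydrochloride and NaNO2 in CH2Cl2/water and kept in solution. It is lithiated with LiN(iPr)2 in THF at -78 °C and added to 2 to give methyl 2-diazo-3-hydroxy-4-methylpent-4-enoate F5. This allylic alcohol is oxidised with IBX in DMSO at rt to 7, so that 5 and 6 are bypassed.

**3. Step 12.** Acyl transfer at a carbonyl flanked by methyl and benzyloxy groups may be slow. That leaves room for ring C-acylation of the electron-rich arenes or acyl exchange at the internal depside link.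

Fallback that removes the ortho benzyl ether from the acylating partner, setting out from 22 and returning at 27. Compound 22 is deallylated directly (Pd(PPh3)4, N-methylaniline, THF) to 4-{[2,4-bis(benzyloxy)-6-methylbenzoyl]oxy}-2-hydroxy-6-methylbenzoic acid F6. This smaller, internally hydrogen-bonded salicylic-type acid is condensed with 15 by DCC in toluene, a known depside coupling for acids with a free ortho hydroxyl. The product is methyl 4-{[4-{[2,4-bis(benzyloxy)-6-methylbenzoyl]oxy}-2-hydroxy-6-methylbenzoyl]oxy}-2-methoxy-6-methylbenzoate F7. Hydrogenolysis (H2, Pd/C, EtOAc) then gives 27.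

## Further compounds

F1 | step 5 | methyl orsellinate (methyl 2,4-dihydroxy-6-methylbenzoate) | COC(=O)c1c(C)cc(O)cc1O
F2 | step 5 | methyl 4-(benzyloxy)-2-hydroxy-6-methylbenzoate | COC(=O)c1c(C)cc(OCc2ccccc2)cc1O
F3 | step 5 | methyl 4-(benzyloxy)-2-methoxy-6-methylbenzoate | COC(=O)c1c(C)cc(OCc2ccccc2)cc1OC
F4 | step 3 | methyl diazoacetate | COC(=O)C=[N+]=[N-]
F5 | step 3 | methyl 2-diazo-3-hydroxy-4-methylpent-4-enoate (racemic) | COC(=O)C(=[N+]=[N-])C(O)C(C)=C
F6 | step 12 | 4-{[2,4-bis(benzyloxy)-6-methylbenzoyl]oxy}-2-hydroxy-6-methylbenzoic acid | OC(=O)c1c(C)cc(OC(=O)c2c(C)cc(OCc3ccccc3)cc2OCc2ccccc2)cc1O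
F7 | step 12 | methyl 4-{[4-{[2,4-bis(benzyloxy)-6-methylbenzoyl]oxy}-2-hydroxy-6-methylbenzoyl]oxy}-2-methoxy-6-methylbenzoate | COC(=O)c1c(C)cc(OC(=O)c2c(C)cc(OC(=O)c3c(C)cc(OCc4ccccc4)cc3OCc3ccccc3)cc2O)cc1OC
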